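**The question.** Has this flask of Z stopped at 80 min, and what stands in it then?

- beta: Z 0.50 mM; the very flask that is asked about, followed so far
- flask: Z 0.50 mM; time 80 min

beta run (percent of the Z charged)

| time / min | Z / % | X / % | J / % |
|---|---|---|---|
| 4.00 | 37.5 | 10.0 | 1.2 |
| 12.0 | 4.2 | 81.2 | 5.6 |
| 20.0 | 0 | 92.2 | 9.0 |
| 30.0 | 0 | 94.2 | 8.1 |

(scatter of a reading: 1 percentage point)

- why nothing more happens at 80 min, or that something still does (it is still moving / all of Z has reacted / forward and back rates have come level)
- share of the Z used up at 80 min
- X at 80 min, in percent of the Z charged
- J at 80 min, in percent of the Z charged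

- percent here means Z units held: one J counts as two
- what was read earlier has a scatter of 1 percentage point, one standard deviation
- the reaction counts as stopped when no species that holds the Z changes by six tenths of a point or more over the second half of the time

**A gap.** At 4.00 min this flask has lost 62.5% of its Z, yet X and J together hold 11.2%. These numbers don't match. But at 20.0 min X and J hold 101%, so I take the missing Z as held by something unread.

**Fraction left.** So I count what is left, not what is made. The unfinished share is the part of the charge not yet in X or J. It reads 88.8% at 4.00 min and 13.2% at 12.0 min. Read between those two times, that gives a mean half-life of the unfinished share of 2.91 min. From 12.0 min to 80 min lie 23.4 half-lives, so if that half-life holds, I reckon <0.001% unfinished, far less than the scatter. I expect this flask to have stopped.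

**The forecast.** It gives all of Z has reacted, conversion 100%, X 92% and J 8.3%. Its ground: “Z reaching zero suggests an irreversible reaction that stopped because its feed ran out”

**The result.** This flask gives all of Z has reacted, conversion 100%, X 92.1% and J 7.88%, so the forecast held.

    Z + 2 X → 3 X (k = 2.40 × 10⁵ M⁻² s⁻¹)
    Z → X (k = 8.70 × 10⁻⁴ s⁻¹)
    Z + X → J (k = 2.20 M⁻¹ s⁻¹)
    Z ⇌ G (K = 1.40, k = 0.0230 s⁻¹)

**One comparison.** At 9.49 min in this flask, Z has a half-life of 0.68 min by the autocatalytic step, shorter than 20 min by the step to J, and X ends at 92.1% against J at 7.88%. G, which the forecast's number doesn't show, stands at 38.3% at 8.00 min, but 9.63 half-lives after 12.0 min, at 40.0 min, G is 0% and Z 0%, and its path changes X at 80 min by nothing.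

**Second flask.** The same flask read at 300 min lies 99.0 half-lives past 12.0 min, so I expect no unfinished share to read. It holds Z 0%, G 0%, X 92.1% and J 7.88%.

All runs were generated by integration with made-up constants.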